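The constants of the five steps are unknown, so I look for something the readings give without them. In the flasks asked about, partner is charged equal to starting material and to second substrate, and two catalytic routes plus the uncatalysed step draw on it, so I write its balance.

| setting | zeta | alpha | west | north | north-west | east |
|---|---|---|---|---|---|---|
| starting material | 0.10 M | 0.10 M | 0.10 M | 0.10 M | 0.10 M | 0.10 M |
| second substrate | 0.10 M | 0.10 M | 0.100 M | 0.100 M | 0.100 M | 0.100 M |
| partner | 0.050 M | 0.20 M | 0.100 M | 0.100 M | 0.100 M | 0.100 M |
| free catalyst | 5 mM | 5 mM | 5.0 mM | 5.0 mM | 5.0 mM | 5.0 mM |
| temperature | −12 °C | 15 °C | −25 °C |  | 25 °C | 0 °C |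
| remark | run made earlier | run made earlier |  | at 25 °C until 3.0 d, from then on at −25 °C |  |  |
| time |  |  | 4.0 d | 4.0 d | 4.0 d | 4.0 d |

zeta run (percent of the starting material charged)

| time / d | target / % | starting material / % |
|---|---|---|
| 0.625 | 1.2 | 97.8 |
| 1.25 | 2.8 | 95.8 |
| 2.00 | 5.0 | 94.3 |
| 2.50 | 5.0 | 93.6 |

alpha run (percent of the starting material charged)

| time / h | target / % | starting material / % |
|---|---|---|
| 1.33 | 2.1 | 96.1 |
| 3.00 | 5.1 | 92.7 |
| 6.00 | 8.3 | 87.6 |
| 15.0 | 17.9 | 75.7 |

(scatter of a reading: 0.3 percentage points)

- the numbers in the tables scatter with a standard deviation of 0.3 percentage points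
- reactions considered so far: starting material + free catalyst <-> catalyst intermediate A; partner + catalyst intermediate A -> free catalyst + target; second substrate + free catalyst <-> catalyst intermediate B; partner + catalyst intermediate B -> free catalyst + second product; starting material + partner -> uncatalysed product

- the flask that comes out highest in amount of target, in percent of the starting material charged, or "all alike" when all lie within 1.5 percentage points (west / north / north-west / east / all alike)
- target at the end, in percent of the starting material charged, west
- target at the end, in percent of the starting material charged, north
- target at the end, in percent of the starting material charged, north-west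
- target at the end, in percent of the starting material charged, east

Partner is never read, but if the target rate goes as c(starting material)·c(partner), alpha's falling rate shows it. I compare the rate up to 3.00 h with the rate from 6.00 h to 15.0 h:

rate: 0.0170 h⁻¹ early, 0.0107 h⁻¹ late, ratio 0.627
c(starting material), late over early: 0.847
c(partner), late over early: 0.740
partner used between the windows, the early level taken as the charge: 0.0519 M
target made meanwhile: 0.0106 M

So in alpha, by this reading, target takes 0.203 of the partner consumed. I call this reading φ, target formed per partner consumed, and carry it.

My first objection is that the uncatalysed step might be eating the partner. But starting material missing from target at 15.0 h is 0.00640 M, catalyst-bound part included, which is less than the partner used. Of the listed steps that use partner, the second-substrate route is the one that remains for the remainder.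

My second objection is temperature. The same reckoning on zeta gives

0.266

The scatter makes this rough, and zeta differs from alpha in partner as well as in temperature, so I cannot put the difference on temperature; but the reading is higher in the colder run, and a warmer flask may lie lower.

Does partner run out in time? Alpha's decay, read at 15 °C with 0.20 M of partner, gives a time constant of 29.9 h, and 4.0 d is 3.21 of these. So I expect partner, charged at 0.100 M against 0.200 M of starting material and second substrate together, to be the limiting reagent in north-west, and for a flask whose partner is used up I commit to an end value of

φ·c(partner)/c(starting material) = 20.3 %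

or somewhat less at 25 °C.

The forecast names north-west, with west 6.5 %, north 23 %, north-west 24 % and east 20 %, on the ground that “The warm flasks therefore plateau”. Its 24 % for north-west is higher than my end value.

The flasks give west 7.08 %, north 8.91 %, north-west 8.92 % and east 17.3 %, so east comes out highest.

    starting material + free catalyst ⇌ catalyst intermediate A (K = 3.40 L mol⁻¹, k = 12.0 L mol⁻¹ h⁻¹, Ea = 56.0 kJ mol⁻¹, ΔH = −12.0 kJ mol⁻¹)
    partner + catalyst intermediate A → free catalyst + target (k = 4.60 L mol⁻¹ h⁻¹, Ea = 45.0 kJ mol⁻¹)
    second substrate + free catalyst ⇌ catalyst intermediate B (K = 6.80 L mol⁻¹, k = 14.0 L mol⁻¹ h⁻¹, Ea = 67.0 kJ mol⁻¹, ΔH = 22.0 kJ mol⁻¹)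
    partner + catalyst intermediate B → free catalyst + second product (k = 16.0 L mol⁻¹ h⁻¹, Ea = 46.0 kJ mol⁻¹)
    starting material + partner → uncatalysed product (k = 0.00590 L mol⁻¹ h⁻¹, Ea = 78.0 kJ mol⁻¹)
    (constants at 0 °C)

In north-west at 4.00 d, partner stands at 0 %, with 0.0848 M of second product against 0.00892 M of target, so φ there is 0.0892, lower than alpha's reading. In east at 0.995 d, catalyst intermediate B falls back 2.1 times faster than it goes on, and left for 40.0 d that flask holds partner at 0 % and target at 21.9 %, a φ of 0.219.

The runs were computed from invented constants; scatter was added.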